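Compounds are numbered 1–26 in the order in which they appear in the steps; the same numbers are used in every section.

## Analysis of the target

Compound 26 is a depside. Ring A, a 2-hydroxy-4-methoxy-6-propylbenzoyl unit, is joined by a single aryl ester bond to the C4 oxygen of ring B, a 2-methoxy-6-pentylbenzoic acid. There is no ring fusion and no stereocenter, so the whole problem is where the substituents sit on two benzene rings. The sensitive points are the inter-ring aryl ester (cleaved or transferred by bases and nucleophiles), the electron-rich, doubly ortho-substituted carboxylic acid of ring B (prone to decarboxylation under acid and heat) and the chelated phenol of ring A. The difficulty is concentrated in ring B: C1, C2, C4 and C6 carry four different substituents, and the two oxygens of what is formally a resorcinol must end up unlike, a methyl ether at C2 and an acyl group at C4. Ring A poses the same question in milder form, and the ester must be made from a 2,6-disubstituted benzoic acid. The route rests on the 1,3 relation of the C2 and C4 oxygens of ring B, with unsubstituted C3 between them and carbon substituents on C1 and C6. A benzannulation that takes the C2 oxygen from a ketene carbonyl and the C4 oxygen from an ynol ether delivers them as a free phenol and a silyl ether as the ring forms, while the alkene of the vinylketene supplies the carboxyl carbon at C1 and the pentyl chain at C6.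

## Retrosynthetic reasoning

**26 to 25.** The ring B acid and the ring A ortho hydroxyl are both carried as benzyl derivatives in 25, so the last step cuts only two benzylic C–O bonds. Hydrogenolysis is neutral and leaves the inter-ring ester alone, which a basic ester hydrolysis would not.

**25 to 18 and 23.** The ester C–O bond between the ring A carbonyl carbon and the C4 oxygen of ring B is cut. It is the only bond linking the rings, so the cut is fully convergent and gives phenol 18, whose C4 hydroxyl is its only free hydroxyl, and acid 23. Forward, a hindered acid must acylate a phenol; activation as the mixed anhydride 24 is planned, which reacts through an acylium ion.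

**18 to 17 to 16.** The C2 O–methyl bond and the C4 O–silicon bond are removed in turn. These are group changes only. They lead to 16, the point at which the two ring B oxygens are already told apart, a free chelated phenol at C2 and a silyl ether at C4, so each can be addressed separately.

**16 to 7 and 11 (key disconnection).** Ring B is opened at three bonds: C2–C3 and C4–C5, which attach the two carbons of siloxyalkyne 11, and C1–C2, which closes the ring. The remaining four carbons (C2, C5, C6, C1) are diazo ketone 7, which by Wolff rearrangement becomes vinylketene 12. Cutting here means no substituent has to be introduced onto a preformed arene: every position is fixed by the connectivity of the two partners. The forward reaction needs one regiochemical outcome, bonding of the unsubstituted alkyne carbon to the ketene carbonyl carbon.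

**7 to 5 to 3.** The diazo carbon is traced to the methyl group of ketone 5 by diazo transfer. Acylation of a diazoalkane by acid chloride 4 was not chosen as the main path, because the alkene in this series is flanked by two carbonyl groups and would take up a free diazoalkane as a dipolarophile. The C–CH3 bond of 5 is cut back to acid 3 through 4, a ketone synthesis from an acyl chloride and a methylzinc reagent.

**3 to 1 and 2.** The C=C bond of 3 is cut by a Wittig disconnection into α-keto acid 1 and stabilized ylide 2. This puts the pentyl group and the future acyl carbon on one alkene carbon and the benzyl ester on the other without ambiguity. The E geometry that such ylides favour is also the one the ring closure wants.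

**11 to 8 and 9.** Siloxyalkyne 11 is cut at the O–Si bond into silyl chloride 9 and lithium ethynolate 10. The ynolate is traced to isoxazole 8, whose 5-lithio derivative falls apart into a nitrile and 10.

**23 to 19.** Ring A is not built but elaborated from a purchased ring. Acid 23 goes back by oxidation level to aldehyde 22, by two O-alkyl disconnections to 21 and 20, and by removal of the formyl carbon to symmetrical resorcinol 19. Here the two oxygens are told apart by the hydrogen bond between the formyl group and its ortho hydroxyl.

## Alternatives that were turned down

**Alternative 1:** Ring B would come from a benzene that already carries its three heteroatom substituents, 1-fluoro-3-methoxy-5-(triisopropylsilyloxy)benzene A2, by cutting the C6–pentyl and C1–carboxyl bonds.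
- Forward step: pentyllithium A3 removes the proton between fluorine and methoxy and fluoride leaves to give an aryne. A second equivalent of A3 adds at the aryne carbon remote from the methoxy group, and carboxylation of the aryllithium gives 2-methoxy-6-pentyl-4-(triisopropylsilyloxy)benzoic acid A1 in one flask.
- For it: two ring bonds form in one operation, and the methoxy group steers both the deprotonation and the direction of addition. The path to ring B is clearly shorter than the annulation, which needs five steps to reach 16; on step economy this alternative is the stronger one.
- Against it:
  - A2 has a second position flanked by fluorine, next to the silyloxy group, and an aryne formed from that side leads to the isomer with the two oxygens interchanged.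
  - An aryllithium beside a silyl ether can undergo oxygen-to-carbon silyl migration.
  - The alkyllithium is base and nucleophile at once, so biaryl formation and ketone formation at the carboxylation stage compete.
  - The unlike oxygens are not created; they must already be present in A2.
- Comparison: the chosen strategy gives up brevity for certainty of position. The only selectivity at issue is the orientation of an electronically biased (2+2) addition, not a kinetic choice among three ring hydrogens.

**Alternative 2:** The disconnection lies in ring A: the bond between its carboxyl-bearing carbon and its propyl-bearing carbon is cut, giving the open-chain 6-(2,4-dioxoheptyl)-2,2-dimethyl-4H-1,3-dioxin-4-one A5.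
- Forward step: the nucleophilic C5 of the dioxinone adds to the propyl ketone in an intramolecular aldol reaction, and dehydration with enolization gives 7-hydroxy-2,2-dimethyl-5-propyl-4H-1,3-benzodioxin-4-one A4.
- For it: the ring forms under mild conditions with its two oxygens unlike from the outset. After methylation of the free hydroxyl, A4 is an activated salicylate that the phenoxide of 18 could open directly to the inter-ring ester with the ortho hydroxyl free. On the ester-forming step and on protecting-group economy for ring A this is stronger than the chosen route, which needs a benzyl ether and an anhydride activation.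
- Against it:
  - The effort goes into the easy ring, which is reached from symmetrical 19 in four standard steps.
  - Ring B is left untouched, so 18 would still have to be made by other means.
  - A5 is a polycarbonyl chain that takes several steps to assemble and tends to cyclize or fragment early.
  - Opening a benzodioxinone that has a substituent next to its carbonyl group with a weakly nucleophilic phenoxide is slow.
- Comparison: the chosen plan spends its key step on ring B, where the structural problem is, and accepts a conventional solution for ring A.

**Alternative 3:** The disconnection again lies in ring A, but on the assembled ester: ring A bonds C1–C2 and C5–C6 are cut. This gives benzyl 4-(hex-2-ynoyloxy)-2-methoxy-6-pentylbenzoate A7, made by acylation of 18, and Brassard's diene A8.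
- Forward step: Diels–Alder addition of A8 to the alkyne of A7, then loss of one methoxy group and of the silyl group, aromatizes to benzyl 4-[(2-hydroxy-4-methoxy-6-propylbenzoyl)oxy]-2-methoxy-6-pentylbenzoate A6, the benzyl ester of 26.
- For it: ring A arises directly on the ester oxygen with its free C2 hydroxyl and C4 methyl ether set by the diene. The hindered acylation and the ring A protecting group both disappear, and one hydrogenolysis finishes the synthesis. In late-stage convergence it is at least as good as the chosen route, and it is about three steps shorter on the ring A side.
- Against it: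
  - A7 is an aryl ester of an ynoic acid, so it is both an activated acyl donor and a Michael acceptor. The ketene acetal end of A8 can attack it by conjugate addition or acyl transfer instead of cycloadding.
  - A β-alkyl ynoate is a sluggish dienophile, so the temperatures needed approach those at which A8 decomposes.
  - The plan presupposes 18 and so leaves the ring B substitution problem unsolved.
- Comparison: the chosen strategy solves the ring B problem in its key step and pays with a longer, but entirely conventional, ring A sequence.

Key step: step 5

Remark on the chemistry: 26 has no stereocenter; the only stereochemical element in the route is the E alkene of 3 to 7, taken to be the major Wittig isomer and purified at the stage of 3.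

## Route

Step 1
Reactants: 1 2-oxoheptanoic acid; 2 benzyl (triphenylphosphoranylidene)acetate
Product: 3 (2E)-4-(benzyloxy)-4-oxo-2-pentylbut-2-enoic acid
Conditions: 2 (1.2 equiv), CH2Cl2, 0 °C to rt; extraction into aq. NaHCO3, then acidification
Reagents that add atoms: none
Why: Wittig olefination of the ketone carbonyl of an α-keto acid by a stabilized ylide; the ylide ester should settle trans to the carboxyl group (E), as is usual with pyruvate-type carbonyls, and extraction of the acid into bicarbonate removes the phosphine oxide and any neutral material.

Step 2
Reactants: 3 (2E)-4-(benzyloxy)-4-oxo-2-pentylbut-2-enoic acid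
Product: 5 benzyl (2E)-3-acetyloct-2-enoate, via acid chloride 4 (not isolated)
Conditions: (COCl)2, DMF (cat.), CH2Cl2, 0 °C to rt; then MeZnCl, Pd(PPh3)4 (cat.), THF, 0 °C to rt
Reagents that add atoms: methylzinc chloride, C[Zn]Cl
Why: Acid chloride formation followed by Negishi acylation: oxidative addition of the acyl chloride to zerovalent palladium, transfer of methyl from zinc and reductive elimination give the methyl ketone. The organozinc reagent adds neither to the benzyl ester nor to the electron-poor alkene, and the trans arrangement of the two carbonyl groups rules out a cyclic pseudo-chloride.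

Step 3
Reactants: 5 benzyl (2E)-3-acetyloct-2-enoate
Product: 7 benzyl (2E)-3-(2-diazoacetyl)oct-2-enoate, via trifluoroacetyl diketone 6 (not isolated)
Conditions: LiN(SiMe3)2, THF, −78 °C; CF3CO2CH2CF3, −78 °C; then MsN3, Et3N, H2O, MeCN, rt
Reagents that add atoms: methanesulfonyl azide, CS(=O)(=O)N=[N+]=[N-]
Why: Detrifluoroacetylative (Regitz-type deacylative) diazo transfer: kinetic deprotonation of the methyl group and Claisen trifluoroacetylation activate that carbon, which then takes the diazo group from the sulfonyl azide while the trifluoroacetyl group leaves on the sulfonamide nitrogen. This is the standard entry to α'-diazo enones and it spares the doubly activated alkene a free diazoalkane, which would add to it as a 1,3-dipole.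

Step 4
Reactants: 8 3-phenylisoxazole; 9 triisopropylsilyl chloride
Product: 11 (triisopropylsilyloxy)ethyne, via lithium ethynolate 10 (not isolated)
Conditions: n-BuLi, THF, −78 °C; then 9, −78 °C to 0 °C
Reagents that add atoms: none
Why: Lithiation of the isoxazole at C5 is followed by cycloreversion of the 5-lithio heterocycle into a nitrile and the lithium ynolate, which the bulky silyl chloride silylates on oxygen (O-silylation of an ynolate to a siloxyalkyne). The hindered triisopropylsilyl group disfavours attack at carbon and later oxygen-to-carbon silyl migration.

Step 5
Reactants: 7 benzyl (2E)-3-(2-diazoacetyl)oct-2-enoate; 11 (triisopropylsilyloxy)ethyne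
Product: 16 benzyl 2-hydroxy-6-pentyl-4-(triisopropylsilyloxy)benzoate, via vinylketene 12 (not isolated), via vinylcyclobutenone 13 (not isolated), via dienylketene 14 (not isolated), via cyclohexadienone 15 (not isolated)
Conditions: 11 (1.5 equiv), ClCH2CH2Cl, hν (254 nm, low-pressure Hg lamp), rt; then 80 °C
Reagents that add atoms: none
Why: Irradiation of 7 expels dinitrogen with a 1,2-shift of the alkenyl group (photochemical Wolff rearrangement) and gives the ester-substituted vinylketene 12. The unsubstituted, nucleophilic carbon of 11 bonds to the ketene carbonyl carbon and a (2+2) cycloaddition across the ketene C=C gives the 3-siloxy-4-vinylcyclobutenone 13, which forms C2–C3 and C4–C5. Four-electron electrocyclic opening of 13 gives the dienylketene 14, and a thermal six-electron disrotatory electrocyclization joins the ketene carbon to the ester-bearing alkene carbon (C1–C2), closing the six-membered ring B as cyclohexadienone 15, which enolizes to the arene 16. The closest known reaction type is the Danheiser benzannulation of α-diazo ketones with siloxyalkynes, which gives resorcinol monosilyl ethers. No stereocenter is set: the sp3 carbons of 13 and 15 are transient and are erased by ring opening and tautomerization. The step needs one regiochemical outcome, the 1,3 relation of the two oxygens with hydrogen between them, and the polarization of the ynol ether secures it because its oxygen-free carbon is the only nucleophilic terminus. The E alkene of 7 places the ester on the outside of the triene terminus in 14, the geometry that favours closure, and because the opening of 13 is reversible only the isomer of 14 with ketene and vinyl group cis drains to product.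

Step 6
Reactants: 16 benzyl 2-hydroxy-6-pentyl-4-(triisopropylsilyloxy)benzoate
Product: 17 benzyl 2-methoxy-6-pentyl-4-(triisopropylsilyloxy)benzoate
Conditions: MeI, K2CO3, acetone, reflux
Reagents that add atoms: iodomethane, CI
Why: Williamson O-methylation of the chelated salicylate hydroxyl, the only free hydroxyl of 16. In dry acetone there is no nucleophile able to remove the hindered aryl silyl ether, so the C4 oxygen stays masked and only C2 is methylated.

Step 7
Reactants: 17 benzyl 2-methoxy-6-pentyl-4-(triisopropylsilyloxy)benzoate
Product: 18 benzyl 4-hydroxy-2-methoxy-6-pentylbenzoate
Conditions: Bu4NF, AcOH, THF, 0 °C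
Reagents that add atoms: none
Why: Fluoride-induced cleavage of the aryl silyl ether, driven by the strength of the Si–F bond. Acetic acid buffers the phenoxide so that the benzyl ester is not attacked.

Step 8
Reactants: 19 divarinol (5-propylbenzene-1,3-diol)
Product: 20 2,4-dihydroxy-6-propylbenzaldehyde
Conditions: POCl3, DMF, 0 °C to rt; then H2O, 50 °C
Reagents that add atoms: N,N-dimethylformamide, CN(C)C=O; water, O
Why: Vilsmeier–Haack formylation of an electron-rich arene. Attack should occur at C4 (identical with C6 by symmetry), para to one hydroxyl and ortho to the other, in preference to the more crowded C2 between the hydroxyls, and hydrolysis of the iminium salt releases the aldehyde.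

Step 9
Reactants: 20 2,4-dihydroxy-6-propylbenzaldehyde
Product: 21 2-hydroxy-4-methoxy-6-propylbenzaldehyde
Conditions: MeI (1.05 equiv), K2CO3, acetone, rt
Reagents that add atoms: iodomethane, CI
Why: Selective Williamson methylation. The C4 hydroxyl, para to the formyl group, is the more acidic and is not hydrogen-bonded, whereas the C2 hydroxyl is held in a chelate with the aldehyde, so one equivalent of alkylating agent should go to C4.

Step 10
Reactants: 21 2-hydroxy-4-methoxy-6-propylbenzaldehyde
Product: 22 2-(benzyloxy)-4-methoxy-6-propylbenzaldehyde
Conditions: BnBr, K2CO3, DMF, 60 °C
Reagents that add atoms: benzyl bromide, BrCc1ccccc1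
Why: Williamson benzylation of the chelated phenol under more forcing conditions in a dipolar aprotic solvent. The benzyl ether keeps this hydroxyl out of the oxidation and the ester coupling and is removed at the end together with the benzyl ester.

Step 11
Reactants: 22 2-(benzyloxy)-4-methoxy-6-propylbenzaldehyde
Product: 23 2-(benzyloxy)-4-methoxy-6-propylbenzoic acid
Conditions: NaClO2, NaH2PO4, 2-methylbut-2-ene, t-BuOH/H2O, rt
Reagents that add atoms: sodium chlorite, [Na+].[O-]Cl=O
Why: Pinnick oxidation of the aldehyde to the acid by chlorous acid. The alkene scavenger removes hypochlorous acid and so protects the electron-rich ring from chlorination; the ethers are inert.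

Step 12
Reactants: 18 benzyl 4-hydroxy-2-methoxy-6-pentylbenzoate; 23 2-(benzyloxy)-4-methoxy-6-propylbenzoic acid
Product: 25 benzyl 4-{[2-(benzyloxy)-4-methoxy-6-propylbenzoyl]oxy}-2-methoxy-6-pentylbenzoate, via mixed trifluoroacetic anhydride 24 (not isolated)
Conditions: (CF3CO)2O, toluene, rt
Reagents that add atoms: none
Why: Esterification through a mixed carboxylic trifluoroacetic anhydride, the classical depside coupling. The electron-rich 2,6-disubstituted acid ionizes readily to a linear acylium ion, which escapes the steric shielding that hampers tetrahedral addition, and the C4 hydroxyl is the only free nucleophile of 18.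

Step 13
Reactants: 25 benzyl 4-{[2-(benzyloxy)-4-methoxy-6-propylbenzoyl]oxy}-2-methoxy-6-pentylbenzoate
Product: 26 4-[(2-hydroxy-4-methoxy-6-propylbenzoyl)oxy]-2-methoxy-6-pentylbenzoic acid (the target)
Conditions: H2 (1 atm), Pd/C, EtOAc, rt
Reagents that add atoms: none
Why: Catalytic hydrogenolysis cleaves both benzylic C–O bonds, the ester and the ether, in one operation. The aryl ester between the rings, the methyl ethers and the arenes are not reduced, and the neutral medium avoids transacylation and decarboxylation of the electron-rich acid.

## Compound list

1 | 2-oxoheptanoic acid | CCCCCC(=O)C(=O)O | starting material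
2 | benzyl (triphenylphosphoranylidene)acetate | O=C(C=P(c1ccccc1)(c1ccccc1)c1ccccc1)OCc1ccccc1 | starting material
3 | (2E)-4-(benzyloxy)-4-oxo-2-pentylbut-2-enoic acid | CCCCC/C(=C\C(=O)OCc1ccccc1)C(=O)O | intermediate
4 | benzyl (2E)-3-(chlorocarbonyl)oct-2-enoate | CCCCC/C(=C\C(=O)OCc1ccccc1)C(Cl)=O | intermediate
5 | benzyl (2E)-3-acetyloct-2-enoate | CCCCC/C(=C\C(=O)OCc1ccccc1)C(C)=O | intermediate
6 | benzyl (2E)-3-(4,4,4-trifluoro-3-oxobutanoyl)oct-2-enoate | CCCCC/C(=C\C(=O)OCc1ccccc1)C(=O)CC(=O)C(F)(F)F | intermediate
7 | benzyl (2E)-3-(2-diazoacetyl)oct-2-enoate | CCCCC/C(=C\C(=O)OCc1ccccc1)C(=O)C=[N+]=[N-] | intermediate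
8 | 3-phenylisoxazole | c1ccc(-c2ccon2)cc1 | starting material
9 | triisopropylsilyl chloride | CC(C)[Si](Cl)(C(C)C)C(C)C | starting material
10 | lithium ethynolate | [Li+].[O-]C#C | intermediate
11 | (triisopropylsilyloxy)ethyne | C#CO[Si](C(C)C)(C(C)C)C(C)C | intermediate
12 | benzyl (2E)-3-(2-oxoethenyl)oct-2-enoate | CCCCC/C(C=C=O)=C\C(=O)OCc1ccccc1 | intermediate
13 | benzyl (2E)-3-[4-oxo-2-(triisopropylsilyloxy)cyclobut-2-en-1-yl]oct-2-enoate (racemic) | CCCCC/C(=C\C(=O)OCc1ccccc1)C1C(=O)C=C1O[Si](C(C)C)(C(C)C)C(C)C | intermediate
14 | benzyl (2E,4E)-7-oxo-3-pentyl-5-(triisopropylsilyloxy)hepta-2,4,6-trienoate | O=C=C/C(O[Si](C(C)C)(C(C)C)C(C)C)=C\C(CCCCC)=C\C(=O)OCc1ccccc1 | intermediate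
15 | benzyl 2-oxo-6-pentyl-4-(triisopropylsilyloxy)cyclohexa-3,5-diene-1-carboxylate (racemic) | CCCCCC1=CC(O[Si](C(C)C)(C(C)C)C(C)C)=CC(=O)C1C(=O)OCc1ccccc1 | intermediate
16 | benzyl 2-hydroxy-6-pentyl-4-(triisopropylsilyloxy)benzoate | CCCCCc1cc(O[Si](C(C)C)(C(C)C)C(C)C)cc(O)c1C(=O)OCc1ccccc1 | intermediate
17 | benzyl 2-methoxy-6-pentyl-4-(triisopropylsilyloxy)benzoate | CCCCCc1cc(O[Si](C(C)C)(C(C)C)C(C)C)cc(OC)c1C(=O)OCc1ccccc1 | intermediate
18 | benzyl 4-hydroxy-2-methoxy-6-pentylbenzoate | CCCCCc1cc(O)cc(OC)c1C(=O)OCc1ccccc1 | intermediate
19 | divarinol (5-propylbenzene-1,3-diol) | CCCc1cc(O)cc(O)c1 | starting material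
20 | 2,4-dihydroxy-6-propylbenzaldehyde | CCCc1cc(O)cc(O)c1C=O | intermediate
21 | 2-hydroxy-4-methoxy-6-propylbenzaldehyde | CCCc1cc(OC)cc(O)c1C=O | intermediate
22 | 2-(benzyloxy)-4-methoxy-6-propylbenzaldehyde | CCCc1cc(OC)cc(OCc2ccccc2)c1C=O | intermediate
23 | 2-(benzyloxy)-4-methoxy-6-propylbenzoic acid | CCCc1cc(OC)cc(OCc2ccccc2)c1C(=O)O | intermediate
24 | 2-(benzyloxy)-4-methoxy-6-propylbenzoic trifluoroacetic anhydride | CCCc1cc(OC)cc(OCc2ccccc2)c1C(=O)OC(=O)C(F)(F)F | intermediate
25 | benzyl 4-{[2-(benzyloxy)-4-methoxy-6-propylbenzoyl]oxy}-2-methoxy-6-pentylbenzoate | CCCCCc1cc(OC(=O)c2c(OCc3ccccc3)cc(OC)cc2CCC)cc(OC)c1C(=O)OCc1ccccc1 | intermediate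
26 | 4-[(2-hydroxy-4-methoxy-6-propylbenzoyl)oxy]-2-methoxy-6-pentylbenzoic acid | CCCCCc1cc(OC(=O)c2c(O)cc(OC)cc2CCC)cc(OC)c1C(=O)O | target

## Step count and least certain steps

Total step count: 13 steps. Longest linear sequence: 8 steps (steps 1, 2, 3, 5, 6, 7, 12 and 13, from 1 to 26); step 4 and steps 8 to 11 are side branches.

**Step 5 (key step).** The alkene of 7 and 12 carries two acceptor groups and absorbs in the range of the lamp, and 12 is more electrophilic than the vinylketenes usually used. The likely failures are therefore:
- light-induced E to Z isomerization, after which the ketene carbon can be captured by the now cis ester carbonyl oxygen in an oxa-six-electron closure to a pyranone instead of by 11;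
- dimerization of 12, or acylation of the product phenol by 12, once 11 runs low;
- incomplete thermal opening of 13.

The fallback gives up the annulation and builds ring B by condensation. It sets out from 9, together with purchased dibenzyl malonate F1 and (3E)-non-3-en-2-one F2, and returns at 16. Michael addition of F1 to F2 and Claisen ring closure (NaH, THF, reflux) should give benzyl 2-hydroxy-4-oxo-6-pentylcyclohex-2-ene-1-carboxylate F3. Dehydrogenation (Br2, DMF, 0 °C, then 80 °C) should aromatize it to benzyl 2,4-dihydroxy-6-pentylbenzoate F4. Silylation of the non-chelated C4 hydroxyl with 9 (imidazole, DMF, 0 °C) should then give 16. In this fallback the two oxygens are told apart by hydrogen bonding to the ester, not by their origin.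

**Step 4.** The parent ynolate 10 has no substituent on carbon, so silylation on carbon (to a silylketene) can compete with silylation on oxygen. The volatile, acid-sensitive ynol ether may also be lost during separation from the nitrile by-product. The fallback changes the ynol ether and the C4 protecting group. It sets out from 7 and returns at 18. Tert-butoxyethyne F5, a known distillable alkoxyalkyne of the class that also serves in this annulation, would replace 11 under the conditions of step 5 and should give benzyl 4-tert-butoxy-2-hydroxy-6-pentylbenzoate F6. Methylation (MeI, K2CO3, acetone) should give benzyl 4-tert-butoxy-2-methoxy-6-pentylbenzoate F7, and CF3CO2H in CH2Cl2 at 0 °C should remove the tert-butyl group to give 18.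

**Step 3.** The base may deprotonate the pentyl CH2 next to the alkene (the vinylogous position of the ester) instead of the methyl group, or the enolate may add to the oxo-enoate of a second molecule, because the substrate is a strong Michael acceptor. The fallback avoids base. It sets out from 3, passes through 4 and returns at 7, replacing steps 2 and 3: 4 is added to excess ethereal CH2N2 at −20 °C and the excess is destroyed at once with AcOH. It makes no compound outside the list (F0). Its own weakness is dipolar addition of the diazoalkane to the alkene, which low temperature and short contact should limit.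

**Step 12.** Acyl transfer may be slow because of the two ortho substituents of the acid. The acylium ion may then attack the electron-rich ring of 18 on carbon, 18 may be held up as its trifluoroacetate, or the benzyl ether may be lost under the acid formed. The fallback replaces the acid-mediated coupling by a base-mediated one. It sets out from 23 and returns at 25: (COCl)2 with catalytic DMF in CH2Cl2 should give 2-(benzyloxy)-4-methoxy-6-propylbenzoyl chloride F8, which is combined with 18 previously deprotonated with NaH in THF at 0 °C to rt.

## Further compounds

F1 | step 5 | dibenzyl malonate | O=C(CC(=O)OCc1ccccc1)OCc1ccccc1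
F2 | step 5 | (3E)-non-3-en-2-one | CCCCC/C=C/C(C)=O
F3 | step 5 | benzyl 2-hydroxy-4-oxo-6-pentylcyclohex-2-ene-1-carboxylate (racemic, relative configuration not controlled) | CCCCCC1CC(=O)C=C(O)C1C(=O)OCc1ccccc1
F4 | step 5 | benzyl 2,4-dihydroxy-6-pentylbenzoate | CCCCCc1cc(O)cc(O)c1C(=O)OCc1ccccc1
F5 | step 4 | tert-butoxyethyne | C#COC(C)(C)C
F6 | step 4 | benzyl 4-tert-butoxy-2-hydroxy-6-pentylbenzoate | CCCCCc1cc(OC(C)(C)C)cc(O)c1C(=O)OCc1ccccc1
F7 | step 4 | benzyl 4-tert-butoxy-2-methoxy-6-pentylbenzoate | CCCCCc1cc(OC(C)(C)C)cc(OC)c1C(=O)OCc1ccccc1
F0 | step 3 | none | none
F8 | step 12 | 2-(benzyloxy)-4-methoxy-6-propylbenzoyl chloride | CCCc1cc(OC)cc(OCc2ccccc2)c1C(Cl)=O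
A1 | alternative 1 | 2-methoxy-6-pentyl-4-(triisopropylsilyloxy)benzoic acid | CCCCCc1cc(O[Si](C(C)C)(C(C)C)C(C)C)cc(OC)c1C(=O)O
A2 | alternative 1 | 1-fluoro-3-methoxy-5-(triisopropylsilyloxy)benzene | COc1cc(F)cc(O[Si](C(C)C)(C(C)C)C(C)C)c1
A3 | alternative 1 | pentyllithium | [Li]CCCCC
A4 | alternative 2 | 7-hydroxy-2,2-dimethyl-5-propyl-4H-1,3-benzodioxin-4-one | CCCc1cc(O)cc2OC(C)(C)OC(=O)c12
A5 | alternative 2 | 6-(2,4-dioxoheptyl)-2,2-dimethyl-4H-1,3-dioxin-4-one | CCCC(=O)CC(=O)CC1=CC(=O)OC(C)(C)O1
A6 | alternative 3 | benzyl 4-[(2-hydroxy-4-methoxy-6-propylbenzoyl)oxy]-2-methoxy-6-pentylbenzoate | CCCCCc1cc(OC(=O)c2c(O)cc(OC)cc2CCC)cc(OC)c1C(=O)OCc1ccccc1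
A7 | alternative 3 | benzyl 4-(hex-2-ynoyloxy)-2-methoxy-6-pentylbenzoate | CCCC#CC(=O)Oc1cc(CCCCC)c(C(=O)OCc2ccccc2)c(OC)c1
A8 | alternative 3 | 1,3-dimethoxy-1-(trimethylsilyloxy)buta-1,3-diene (Brassard's diene, C1 geometry immaterial) | C=C(OC)C=C(OC)O[Si](C)(C)C
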